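The numbers are invented, and the outcome is calculated.

- In this stirred vessel the solid substrate starts undissolved, and the catalyst works on what has entered solution as starting material.

| flask | solid substrate | protic impurity | free catalyst | time |
|---|---|---|---|---|
| zeta | 0.040 mM | 0.00400 mM | 0.20 µM | 25 s |
| alpha | 0.060 mM | 0.00400 mM | 0.20 µM | 25 s |
| epsilon | 0.080 mM | 0.00400 mM | 0.20 µM | 25 s |
| delta | 0.12 mM | 0.00400 mM | 0.20 µM | 25 s |
| beta | 0.20 mM | 0.00400 mM | 0.20 µM | 25 s |

    2 free catalyst ⇌ resting dimer, settled at all times (K1 = 2.2 × 10⁷ M⁻¹)
    catalyst intermediate A ⇌ catalyst intermediate B (K2 = 0.50, k2 = 93 s⁻¹)
    catalyst intermediate B → free catalyst + target (k3 = 1300 s⁻¹)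
    starting material + protic impurity → quenched substrate (k4 = 19000 M⁻¹ s⁻¹)
    solid substrate ⇌ starting material, rate k5*(cs5 - [starting material]) while solid is left; crystals form when [starting material] > cs5 (cs5 = 0.19 mM, k5 = 0.024 s⁻¹)
    starting material + free catalyst → catalyst intermediate A (k6 = 2.2 × 10⁵ M⁻¹ s⁻¹)

- a doubled species enters its step squared and goes two at a time
- given per volume of solution although it is solid: solid substrate
- at the start none of the solid substrate is in solution
- a step back or a flat step of under half a percent of the largest counts as no turn
- "hardly changes" means that all values lie within two and a half points (for a concentration: within two and a half percent of the largest)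
- a step back or a flat step of under half a percent of the largest counts as no turn
- run time (zeta): 25 s

1. [target] at the end for zeta, alpha, epsilon, delta, beta, in this order
2. how the row runs (rises, then falls / rises all the way / hardly changes / falls all the way / falls, then rises)

- We compare two times: the dissolving time, 41.7 s, and the run, 25 s, whose ratio is 0.600.
- Dissolving runs at 0.024 s⁻¹ times the gap between the solubility, 0.19 mM, and c(starting material), and that concentration stays at zero or above. So the flow stays at or below its starting value, and a run can dissolve up to a ceiling of 0.114 mM.
- The impurity and the catalyst remove starting material, so c(starting material) stays at or below the amount dissolved, which keeps the gap at least as wide as we reckon it with no consumption.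
- That reckoning gives a lower bound on what a run dissolves while solid remains: the solubility times the exponential approach completed at this ratio, 0.0857 mM. We call this the dissolving reach.
- Neither limit contains a rate of the impurity or the catalyst, so the dissolving time and the run are the two times we carry.
- Zeta, alpha and epsilon are charged below the reach, so we expect their solid to be gone before the end, and sooner at the smaller charge, leaving less starting material to make target.
- Delta and beta are charged above the ceiling, so both still hold solid at the end. The flow depends on c(starting material) and not on the solid left, so these two run the same course. We therefore commit to a row that climbs through epsilon and ends in a flat step from delta to beta: scoring a climb by how far the smallest charge lies under the reach, and the other shapes by that charge against the reach or the ceiling, the row rises all the way.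
- The forecast gave 0.0081 mM, 0.0109 mM, 0.0123 mM, 0.0126 mM and 0.0126 mM, which rises all the way, and held that “The two largest charges therefore never run out of solid and give identical results.”
- The flask gives 0.00797 mM, 0.0108 mM, 0.0123 mM, 0.0125 mM and 0.0125 mM, and the row rises all the way. In epsilon the solid stands at 0% at 25.0 s, with starting material at 79.6% of the charge.
- In delta the solid was still dissolving while the catalyst turned over: 25.4% of it is left at 25.0 s, so 0.0895 mM has dissolved, more than the reach and less than the ceiling.
- In beta 55.2% of the solid is left at the same time, which also puts the dissolved amount inside those limits, at 0.0895 mM.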